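**Plan**

1. Numbering used throughout: C1 is the ester carbonyl, C2 its CH2, C3–C6 are the ring carbons (C3 OCH, C4 CHEt, C5 CH2, C6 quaternary), C7–C14 the side chain. Retrosynthetic cuts in order: C2–C3; then O2 is taken out from between C3 and C6 and C3 is joined to C6 (1,2-dioxane → cyclobutanol); then C3–C4 and C5–C6 together; then C6–C7; then the ethyl at C8 and the methyl at C10.
2. Enabling feature: ring carbons C3–C4–C5–C6 are a four-carbon chain closed only by the O–O bridge, with acetal-level C3 beside C4 and the fully substituted C6 beside C5. This is a cyclobutane with O2 inserted into one bond. That cyclobutane (C3–OSi next to C4–CO2R) is the Michael–aldol (2+2) adduct of an aldehyde silyl enol ether (C3=C6) and an acrylate (C4=C5).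
3. Forward: C7–C14 by two zirconium-catalysed carboaluminations; C6–C7 by ester enolate alkylation; silyl enol ether; (2+2) closes the cyclobutane (the only carbocycle, opened again later); ester → ethyl; cobalt/O2 ring expansion inserts O2 into C3–C6 and closes the dioxane; C3 alkylation through the ring peroxycarbenium ion adds C1–C2.
4. Stereochemistry: C10 and C8 from the chiral zirconocene; C4 from the chiral Lewis acid of the (2+2); C3 from axial attack on the peroxycarbenium ion, cis to the C4 ethyl. C6 is formed on a planar tertiary radical and cannot be controlled in this disconnection, so the C6 epimers are separated after the last step.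

Key step: step 7

Assumption: (+)-(NMI)2ZrCl2 is taken to give the S centre in both carboaluminations; if the sense is opposite, the enantiomeric catalyst is used. The oxazaborolidine·AlBr3 enantiomer is taken to be the one that gives the (1S) cyclobutane ester.

**Route**

Step 1
Reactants: 1 hex-1-ene
Product: 3 (4S)-4-methyloct-1-ene, via dimethyl[(2S)-2-methylhexyl]alumane 2 (not isolated)
Conditions: Me3Al, (+)-(NMI)2ZrCl2 (cat., NMI = 1-neomenthylindenyl), (MeAlO)n (cat.), CH2Cl2, 0 °C to rt; evaporate; then Zn(OTf)2, CH2=CHBr, PdCl2(DPEphos) (cat.), i-Bu2AlH (cat.), DMF, rt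
Reagents that add atoms: trimethylaluminium C[Al](C)C; vinyl bromide C=CBr
Why: Zirconium-catalysed asymmetric carboalumination (ZACA) adds Me–Al across the terminal alkene with methyl at the internal carbon, the chiral zirconocene choosing the alkene face and so setting C10 as S, and the primary alkylalane is then vinylated by Pd-catalysed cross-coupling (Negishi type, through zinc) without touching that centre.

Step 2
Reactants: 3 (4S)-4-methyloct-1-ene
Product: 5 (2S,4S)-2-ethyl-4-methyloctan-1-ol, via diethyl[(2S,4S)-2-ethyl-4-methyloctyl]alumane 4 (not isolated)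
Conditions: Et3Al, (+)-(NMI)2ZrCl2 (cat.), CH2Cl2, rt; then O2, 0 °C to rt; 3 M HCl
Reagents that add atoms: triethylaluminium CC[Al](CC)CC; dioxygen O=O
Why: A second ZACA, now with Et3Al, sets C8 as S under catalyst control (the remote C10 centre has little influence) and O2 oxidises the primary C–Al bond to the alcohol, at which stage minor stereoisomers left by the two carboaluminations are to be removed by chromatography.

Step 3
Reactants: 5 (2S,4S)-2-ethyl-4-methyloctan-1-ol
Product: 6 (2S,4S)-2-ethyl-1-iodo-4-methyloctane
Conditions: I2, PPh3, imidazole, CH2Cl2, 0 °C to rt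
Reagents that add atoms: iodine II
Why: Appel-type conversion of the primary alcohol to the iodide by SN2 displacement of the oxyphosphonium group; no stereocentre is involved.

Step 4
Reactants: 6 (2S,4S)-2-ethyl-1-iodo-4-methyloctane; 7 ethyl butanoate
Product: 9 ethyl (4S,6S)-2,4-diethyl-6-methyldecanoate (both C2 epimers), via lithium 1-ethoxybut-1-en-1-olate 8 (not isolated)
Conditions: LiN(i-Pr)2, THF, −78 °C; then 6, DMPU, −78 °C to rt
Reagents that add atoms: none
Why: SN2 alkylation of the ester enolate by the primary iodide forms the C6–C7 bond; the new centre at C6 is uncontrolled and need not be controlled because C6 becomes sp2 in step 6.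

Step 5
Reactants: 9 ethyl (4S,6S)-2,4-diethyl-6-methyldecanoate
Product: 10 (4S,6S)-2,4-diethyl-6-methyldecanal (both C2 epimers)
Conditions: i-Bu2AlH, CH2Cl2, −78 °C; then MeOH, aq. potassium sodium tartrate
Reagents that add atoms: none
Why: Partial reduction of the ester at −78 °C should stop at the aldehyde because the tetrahedral aluminium hemiacetal survives until work-up; the side-chain centres are remote from the carbonyl.

Step 6
Reactants: 10 (4S,6S)-2,4-diethyl-6-methyldecanal
Product: 11 {[(4S,6S)-2,4-diethyl-6-methyldec-1-en-1-yl]oxy}tri(propan-2-yl)silane (E/Z mixture)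
Conditions: i-Pr3SiOTf, Et3N, CH2Cl2, 0 °C to rt
Reagents that add atoms: triisopropylsilyl trifluoromethanesulfonate CC(C)[Si](C(C)C)(C(C)C)OS(=O)(=O)C(F)(F)F
Why: Soft enolisation of the α-branched aldehyde (one α-hydrogen only) with silyl triflate and amine gives the trisubstituted silyl enol ether; its E/Z ratio is of no consequence because C6 is planarised again in step 12.

Step 7
Reactants: 11 silyl enol ether; 12 2,2,2-trifluoroethyl prop-2-enoate
Product: 13 2,2,2-trifluoroethyl (1S)-3-ethyl-3-[(2S,4S)-2-ethyl-4-methyloctyl]-2-{[tri(propan-2-yl)silyl]oxy}cyclobutane-1-carboxylate (mixture at ring C2 and C3)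
Conditions: oxazaborolidine·AlBr3 [AlBr3 complex of 1-(2-methylphenyl)-3,3-diphenyltetrahydro-1H,3H-pyrrolo[1,2-c][1,3,2]oxazaborole, C24H24BNO·AlBr3] (10 mol %, one enantiomer, chosen for the required C4 configuration), CH2Cl2, −78 °C
Reagents that add atoms: none
Why: The chiral aluminium Lewis acid binds the acrylate carbonyl, the nucleophilic carbon of the silyl enol ether (future C6) adds to the acrylate β-carbon (C5–C6 bond, quaternary carbon made here), and the aluminium enolate so formed closes at once onto the silyloxocarbenium carbon (C3–C4 bond), a stepwise Michael–aldol (2+2) rather than a concerted cycloaddition. The closest known reaction type is the Lewis-acid-catalysed (2+2) cycloaddition of silyl enol ethers with acrylates (EtAlCl2, Tf2NH or chiral oxazaborolidine·AlBr3); the thermal enamine–acrylate cyclobutane synthesis shows that aldehyde-derived β,β-dialkyl enol derivatives can take part, which is the untested feature here. The cyclobutane closes by 4-exo-trig attack of the enolate carbon on the exocyclic C=O+ bond. C4 is the only new centre that survives to the target and it is fixed by the catalyst, because the tethered oxocarbenium ion can reach only the enolate face on which the Michael attack took place, the face left open by the catalyst; C3 and C6 form as mixtures, which is harmless since C3 becomes a planar cation in step 14 and C6 a planar radical in step 12. The step needs Michael regiochemistry that puts the ester next to the siloxy carbon, secured by the polarity match of the partners, and ring closure faster than silyl transfer or retro-Michael, secured by the bulky i-Pr3Si group and the electron-poor trifluoroethyl ester at −78 °C.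

Step 8
Reactants: 13 cyclobutane ester
Product: 14 {(1R)-3-ethyl-3-[(2S,4S)-2-ethyl-4-methyloctyl]-2-{[tri(propan-2-yl)silyl]oxy}cyclobutyl}methanol
Conditions: LiAlH4, Et2O, 0 °C
Reagents that add atoms: none
Why: Hydride reduction of the activated ester to the primary alcohol while the silyl ether stays on, which prevents retro-aldol opening of the β-oxy ester; reduction is faster than enolisation, so C4 keeps its configuration (the descriptor changes only through priorities).

Step 9
Reactants: 14 cyclobutylmethanol
Product: 15 {(1R)-3-ethyl-3-[(2S,4S)-2-ethyl-4-methyloctyl]-2-{[tri(propan-2-yl)silyl]oxy}cyclobutyl}methyl 4-methylbenzenesulfonate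
Conditions: TsCl, pyridine, DMAP (cat.), CH2Cl2, 0 °C to rt
Reagents that add atoms: 4-methylbenzenesulfonyl chloride Cc1ccc(cc1)S(Cl)(=O)=O
Why: Sulfonylation of the primary alcohol; no bond to a stereocentre is broken.

Step 10
Reactants: 15 tosylate
Product: 16 {[(4S)-2,4-diethyl-2-[(2S,4S)-2-ethyl-4-methyloctyl]cyclobutyl]oxy}tri(propan-2-yl)silane
Conditions: MeMgBr, Li2CuCl4 (cat.), THF, −20 °C to rt
Reagents that add atoms: methylmagnesium bromide C[Mg]Br
Why: Copper-catalysed sp3–sp3 coupling of the primary tosylate with the methyl Grignard reagent (SN2 at CH2) turns the C4 substituent into ethyl without touching C4.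

Step 11
Reactants: 16 silyl ether
Product: 17 (4S)-2,4-diethyl-2-[(2S,4S)-2-ethyl-4-methyloctyl]cyclobutan-1-ol
Conditions: Bu4NF, THF, 50 °C
Reagents that add atoms: none
Why: Fluoride cleaves the Si–O bond and frees the secondary cyclobutanol needed for alkoxy radical formation.

Step 12
Reactants: 17 cyclobutanol
Product: 19 (4S)-4,6-diethyl-6-[(2S,4S)-2-ethyl-4-methyloctyl]-1,2-dioxan-3-ol (mixture at C3 and C6), via (2S)-2-ethyl-4-[(2S,4S)-2-ethyl-4-methyloctyl]-4-hydroperoxyhexanal 18 (not isolated)
Conditions: Co(acac)2 (cat.), O2 (1 atm), CH2Cl2, rt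
Reagents that add atoms: dioxygen O=O
Why: Cobalt-mediated aerobic ring expansion of a cyclobutanol, in which the cyclobutyloxy radical undergoes strain-driven β-scission toward the more substituted C6, the tertiary radical captures O2 and the hydroperoxide closes onto the C3 aldehyde; C6 is created here on a planar radical with no controlling element, so both C6 epimers are expected and are carried on together, while C4 is not touched under these neutral conditions.

Step 13
Reactants: 19 1,2-dioxan-3-ol
Product: 20 (4S)-4,6-diethyl-6-[(2S,4S)-2-ethyl-4-methyloctyl]-1,2-dioxan-3-yl acetate (mixture at C3 and C6)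
Conditions: Ac2O, pyridine, DMAP (cat.), CH2Cl2, 0 °C
Reagents that add atoms: acetic anhydride CC(=O)OC(C)=O
Why: Acylation of the peroxy-hemiacetal hydroxyl installs the leaving group for ionisation; the anomeric configuration is irrelevant.

Step 14
Reactants: 20 acetate; 21 tert-butyl[(1-methoxyethenyl)oxy]dimethylsilane
Product: 22 methyl 2-[(3S,4S,6S)-4,6-diethyl-6-[(2S,4S)-2-ethyl-4-methyloctyl]-1,2-dioxan-3-yl]acetate (target)
Conditions: Me3SiOTf (cat.), CH2Cl2, −78 °C; chromatography
Reagents that add atoms: none
Why: The silyl triflate ionises the anomeric acetate to the ring peroxycarbenium ion, which the silyl ketene acetal attacks (Mukaiyama type) along the axial trajectory of the half-chair that keeps the C4 ethyl pseudoequatorial (the other half-chair suffers a syn-axial clash between the C4 ethyl and the axial C6 alkyl), so that CH2CO2Me should enter cis to the C4 ethyl and set C3 as S; the (6S) compound is then separated from its C6 epimer.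

**Compound list**

1 | hex-1-ene | C=CCCCC | starting material
2 | dimethyl[(2S)-2-methylhexyl]alumane | CCCC[C@H](C)C[Al](C)C | intermediate
3 | (4S)-4-methyloct-1-ene | CCCC[C@H](C)CC=C | intermediate
4 | diethyl[(2S,4S)-2-ethyl-4-methyloctyl]alumane | CCCC[C@H](C)C[C@H](CC)C[Al](CC)CC | intermediate
5 | (2S,4S)-2-ethyl-4-methyloctan-1-ol | CCCC[C@H](C)C[C@H](CC)CO | intermediate
6 | (2S,4S)-2-ethyl-1-iodo-4-methyloctane | CCCC[C@H](C)C[C@H](CC)CI | intermediate
7 | ethyl butanoate | CCCC(=O)OCC | starting material
8 | lithium 1-ethoxybut-1-en-1-olate | [Li+].CCC=C([O-])OCC | intermediate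
9 | ethyl (4S,6S)-2,4-diethyl-6-methyldecanoate (C2 epimers) | CCCC[C@H](C)C[C@H](CC)CC(CC)C(=O)OCC | intermediate
10 | (4S,6S)-2,4-diethyl-6-methyldecanal (C2 epimers) | CCCC[C@H](C)C[C@H](CC)CC(CC)C=O | intermediate
11 | {[(4S,6S)-2,4-diethyl-6-methyldec-1-en-1-yl]oxy}tri(propan-2-yl)silane (E/Z) | CCCC[C@H](C)C[C@H](CC)CC(CC)=CO[Si](C(C)C)(C(C)C)C(C)C | intermediate
12 | 2,2,2-trifluoroethyl prop-2-enoate | C=CC(=O)OCC(F)(F)F | starting material
13 | 2,2,2-trifluoroethyl (1S)-3-ethyl-3-[(2S,4S)-2-ethyl-4-methyloctyl]-2-{[tri(propan-2-yl)silyl]oxy}cyclobutane-1-carboxylate | CCCC[C@H](C)C[C@H](CC)CC1(CC)C[C@H](C(=O)OCC(F)(F)F)C1O[Si](C(C)C)(C(C)C)C(C)C | intermediate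
14 | {(1R)-3-ethyl-3-[(2S,4S)-2-ethyl-4-methyloctyl]-2-{[tri(propan-2-yl)silyl]oxy}cyclobutyl}methanol | CCCC[C@H](C)C[C@H](CC)CC1(CC)C[C@H](CO)C1O[Si](C(C)C)(C(C)C)C(C)C | intermediate
15 | {(1R)-3-ethyl-3-[(2S,4S)-2-ethyl-4-methyloctyl]-2-{[tri(propan-2-yl)silyl]oxy}cyclobutyl}methyl 4-methylbenzenesulfonate | CCCC[C@H](C)C[C@H](CC)CC1(CC)C[C@H](COS(=O)(=O)c2ccc(C)cc2)C1O[Si](C(C)C)(C(C)C)C(C)C | intermediate
16 | {[(4S)-2,4-diethyl-2-[(2S,4S)-2-ethyl-4-methyloctyl]cyclobutyl]oxy}tri(propan-2-yl)silane | CCCC[C@H](C)C[C@H](CC)CC1(CC)C[C@H](CC)C1O[Si](C(C)C)(C(C)C)C(C)C | intermediate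
17 | (4S)-2,4-diethyl-2-[(2S,4S)-2-ethyl-4-methyloctyl]cyclobutan-1-ol | CCCC[C@H](C)C[C@H](CC)CC1(CC)C[C@H](CC)C1O | intermediate
18 | (2S)-2-ethyl-4-[(2S,4S)-2-ethyl-4-methyloctyl]-4-hydroperoxyhexanal (C4 epimers) | CCCC[C@H](C)C[C@H](CC)CC(CC)(OO)C[C@H](CC)C=O | intermediate
19 | (4S)-4,6-diethyl-6-[(2S,4S)-2-ethyl-4-methyloctyl]-1,2-dioxan-3-ol (mixture at C3 and C6) | CCCC[C@H](C)C[C@H](CC)CC1(CC)C[C@H](CC)C(O)OO1 | intermediate
20 | (4S)-4,6-diethyl-6-[(2S,4S)-2-ethyl-4-methyloctyl]-1,2-dioxan-3-yl acetate (mixture at C3 and C6) | CCCC[C@H](C)C[C@H](CC)CC1(CC)C[C@H](CC)C(OC(C)=O)OO1 | intermediate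
21 | tert-butyl[(1-methoxyethenyl)oxy]dimethylsilane | C=C(OC)O[Si](C)(C)C(C)(C)C | starting material
22 | methyl 2-[(3S,4S,6S)-4,6-diethyl-6-[(2S,4S)-2-ethyl-4-methyloctyl]-1,2-dioxan-3-yl]acetate | CCCC[C@H](C)C[C@H](CC)C[C@@]1(CC)C[C@H](CC)[C@H](CC(=O)OC)OO1 | target

**Count and risks**

Total step count: 14. Longest linear sequence: 14 steps (1 → 22).

Steps most likely to fail:

1. Step 7 (key step). The Michael adduct may be diverted by silyl transfer to an open-chain ester or may revert, and an acyclic E/Z enol ether may be discriminated poorly by the chiral Lewis acid, eroding enantiofacial control at C4. Fallback (sets out from 11, returns at 14): stereocontrol is moved from the catalyst to a covalently bound auxiliary and activation to an achiral aluminium Lewis acid. (+)-8-Phenylmenthol is acylated with acryloyl chloride and Et3N to (+)-8-phenylmenthyl prop-2-enoate F1. F1 and 11 are combined under EtAlCl2 (CH2Cl2, −78 °C) to give the 8-phenylmenthyl cyclobutanecarboxylate F2, in which the aryl group should shield one face of the ester enolate during ring closure. The C4 diastereomers are separated, and LiAlH4 reduction of F2 releases the auxiliary and gives alcohol 14. The antipodal auxiliary is used if the sense of induction is opposite.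

2. Step 12. The cyclobutyloxy radical may be diverted (oxidation to the cyclobutanone, β-scission toward C4), or the hydroperoxide may be reduced at cobalt before it closes. Fallback (sets out from 17, returns at 19): radical generation and oxygenation are separated. Hypoiodite fragmentation of 17 (PhI(OAc)2, I2, visible light, cyclohexane) gives the tertiary iodo aldehyde F3. Silver-assisted substitution of the iodide by hydrogen peroxide (AgO2CCF3, anhydrous H2O2, Et2O, 0 °C) gives hydroperoxy aldehyde 18, which closes to 19. The lack of facial discrimination at C6 is inherent to any passage through the C6 radical or cation and is not remedied by this fallback; separation of the C6 epimers remains necessary.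

3. Step 14. Attack through a twist-boat may erode the 3,4-cis selectivity, or the peroxycarbenium ion may lose a proton or fragment by O–O heterolysis before the C–C bond forms. Fallback (sets out from 19, returns at 22): the C1–C2 unit is attached by olefination instead of cation chemistry. Lactol 19, through its open form 18, reacts with Ph3P=CHCO2Me (CH2Cl2, rt) to give the hydroperoxy enoate F4. 6-Exo oxa-Michael ring closure (Et2NH, CF3CH2OH, rt) gives 22 together with its C3 epimer, which is removed by chromatography.

Further compounds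
F1 | step 7 | (1S,2R,5S)-5-methyl-2-(2-phenylpropan-2-yl)cyclohexyl prop-2-enoate | C=CC(=O)O[C@H]1C[C@@H](C)CC[C@@H]1C(C)(C)c1ccccc1
F2 | step 7 | (1S,2R,5S)-5-methyl-2-(2-phenylpropan-2-yl)cyclohexyl (1S)-3-ethyl-3-[(2S,4S)-2-ethyl-4-methyloctyl]-2-{[tri(propan-2-yl)silyl]oxy}cyclobutane-1-carboxylate | CCCC[C@H](C)C[C@H](CC)CC1(CC)C[C@H](C(=O)O[C@H]2C[C@@H](C)CC[C@@H]2C(C)(C)c2ccccc2)C1O[Si](C(C)C)(C(C)C)C(C)C
F3 | step 12 | (2S)-2-ethyl-4-[(2S,4S)-2-ethyl-4-methyloctyl]-4-iodohexanal | CCCC[C@H](C)C[C@H](CC)CC(CC)(I)C[C@H](CC)C=O
F4 | step 14 | methyl (2E,4S)-4-ethyl-6-[(2S,4S)-2-ethyl-4-methyloctyl]-6-hydroperoxyoct-2-enoate | CCCC[C@H](C)C[C@H](CC)CC(CC)(OO)C[C@H](CC)/C=C/C(=O)OC
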